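The decalin is opened across ring B at C5–C10 and C6–C7 (labdane numbering; ring A: C1–C5, C10; ring B: C5–C10). One intramolecular Diels–Alder reaction of an acyclic 1,3,9-decatriene closes rings A and B at once: the (E)-vinyl sulfone C5=C6 adds to the diene C7=C8–C9=C10 and sets C5, C6 and the quaternary C10 under control of C2 and C4. The step exploits ring B with its exocyclic methylene on C8 next to C9–H: a 2-(silylmethyl)diene leaves an allylsilane whose protodesilylation creates both. The precursor carries the sulfone on C6 and the C2/C4 stereocentres in the tether.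

Key step: step 11

Remark: further atom labels follow the labdane skeleton (C17 exocyclic CH2, C18/C19 methyl/acetoxymethyl carbons on C4, C20 methyl on C10, C11–C13 and C16 the oxobutyl chain; α = face opposite to C20); "dienyl" stands for the (2E)-2-methyl-3-[2-(2-methyl-1,3-dioxolan-2-yl)ethyl]-4-[(trimethylsilyl)methyl]penta-2,4-dien-1-yl group (C1, C10, C20, C9, C11–C13, C16, C8, C7, C17).

Step 1
Reactants: 1 methyl acetoacetate; 2 2-(2-bromoethyl)-2-methyl-1,3-dioxolane
Product: 3 methyl 2-acetyl-4-(2-methyl-1,3-dioxolan-2-yl)butanoate (racemic)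
Conditions: K2CO3, NaI (cat.), DMF, 60 °C
Reagents that add atoms: none
Why: C-alkylation of the β-keto ester enolate by a primary bromide (acetoacetic ester alkylation) brings in C11–C13 and C16 with the ketone already masked as a dioxolane.

Step 2
Reactants: 3 methyl 2-acetyl-4-(2-methyl-1,3-dioxolan-2-yl)butanoate
Product: 4 methyl (E)-2-[2-(2-methyl-1,3-dioxolan-2-yl)ethyl]-3-(trifluoromethylsulfonyloxy)but-2-enoate
Conditions: Tf2O, aq. Me4NOH, toluene, 5 °C
Reagents that add atoms: triflic anhydride, O=S(=O)(OS(=O)(=O)C(F)(F)F)C(F)(F)F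
Why: O-sulfonylation of the enolate (enol triflate formation), in which the non-chelated tetramethylammonium enolate should place the oxygen anti to the ester and so fix the C9=C10 geometry (triflate trans to C8, C20 cis to C8).

Step 3
Reactants: 4 methyl (E)-2-[2-(2-methyl-1,3-dioxolan-2-yl)ethyl]-3-(trifluoromethylsulfonyloxy)but-2-enoate
Product: 5 methyl (E)-2-[2-(2-methyl-1,3-dioxolan-2-yl)ethyl]-3-(trimethylstannyl)but-2-enoate
Conditions: Me3SnSnMe3, Pd(PPh3)4 (cat.), LiCl, THF, 65 °C
Reagents that add atoms: hexamethylditin, C[Sn](C)(C)[Sn](C)(C)C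
Why: palladium-catalysed stannylation of an enol triflate (Stille-type coupling with a distannane) should proceed with retention of the alkene geometry.

Step 4
Reactants: 5 methyl (E)-2-[2-(2-methyl-1,3-dioxolan-2-yl)ethyl]-3-(trimethylstannyl)but-2-enoate
Product: 7 (E)-trimethyl[3-[2-(2-methyl-1,3-dioxolan-2-yl)ethyl]-4-(trimethylsilylmethyl)penta-2,4-dien-2-yl]stannane, via carbinol 6 (not isolated)
Conditions: Me3SiCH2MgCl, CeCl3, THF, −78 °C to rt; then SiO2, CH2Cl2, rt
Reagents that add atoms: (trimethylsilyl)methylmagnesium chloride, C[Si](C)(C)C[Mg]Cl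
Why: double 1,2-addition of the cerium-modified Grignard reagent to the ester followed by Peterson elimination turns the ester carbon (C8) into a 2-substituted allylsilane and completes the diene C7=C8(C17H2SiMe3)–C9=C10.

Step 5
Reactants: 7 (E)-trimethyl[3-[2-(2-methyl-1,3-dioxolan-2-yl)ethyl]-4-(trimethylsilylmethyl)penta-2,4-dien-2-yl]stannane; 8 (R)-epichlorohydrin
Product: 11 (R)-2-dienyloxirane, via alkenyllithium 9 (not isolated), via chlorohydrin 10 (not isolated)
Conditions: MeLi, THF, −78 to −20 °C; then BF3·OEt2 (promoter), 8, −78 °C; then NaOH, MeOH–H2O, rt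
Reagents that add atoms: none
Why: tin–lithium exchange with retention, Lewis-acid-assisted epoxide opening at the CH2 terminus (forms C1–C10) and base-induced ring closure of the chlorohydrin, with the C2 stereocentre taken unchanged from 8.

Step 6
Reactants: 11 (R)-2-dienyloxirane; 12 propionic acid
Product: 14 (5S)-5-dienyl-3-methyldihydrofuran-2(3H)-one (C3 epimers), via hydroxy acid 13 (not isolated)
Conditions: LiN(iPr)2 (2.2 equiv per 12), THF, 0 °C; then 11, 45 °C; AcOH; toluene, 80 °C
Reagents that add atoms: none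
Why: epoxide opening at C3 by the carboxylic acid dianion and lactonisation of the γ-hydroxy acid tie C2–O and the future C19 into a γ-butyrolactone template.

Step 7
Reactants: 14 (5S)-5-dienyl-3-methyldihydrofuran-2(3H)-one; 15 (E)-1,2-bis(phenylsulfonyl)ethene
Product: 16 (3S,5R)-5-dienyl-3-methyl-3-[(E)-2-(phenylsulfonyl)ethenyl]dihydrofuran-2(3H)-one
Conditions: LiN(iPr)2, THF, −78 °C; then 15, −78 to −40 °C
Reagents that add atoms: none
Why: conjugate addition–elimination of the lactone enolate on the bis-sulfone (enolate vinylation) should occur anti to the C2 side chain on the five-membered ring, which sets the quaternary C4 (vinyl sulfone trans, C18 cis to the side chain) and installs the activated (E)-dienophile C5=C6.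

Step 8
Reactants: 16 (3S,5R)-5-dienyl-3-methyl-3-[(E)-2-(phenylsulfonyl)ethenyl]dihydrofuran-2(3H)-one
Product: 17 (2S,4R)-4-dienyl-2-methyl-2-[(E)-2-(phenylsulfonyl)ethenyl]butane-1,4-diol
Conditions: iBu2AlH (4 equiv), CH2Cl2, −78 to 0 °C; aq. KNaC4H4O6
Reagents that add atoms: none
Why: hydride reduction of the lactone to the 1,4-diol frees C2–OH and C19–OH, which are trans on the future ring A and so could not stay bridged, while the vinyl sulfone, allylsilane and dioxolane should not react with the electrophilic hydride at low temperature.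

Step 9
Reactants: 17 (2S,4R)-4-dienyl-2-methyl-2-[(E)-2-(phenylsulfonyl)ethenyl]butane-1,4-diol
Product: 18 (2S,4R)-4-dienyl-4-hydroxy-2-methyl-2-[(E)-2-(phenylsulfonyl)ethenyl]butyl acetate
Conditions: AcCl (1.05 equiv), 2,4,6-collidine, CH2Cl2, −78 °C
Reagents that add atoms: acetyl chloride, CC(=O)Cl
Why: kinetically controlled acylation of the primary alcohol in the presence of the secondary one installs the C19 acetate of the target.

Step 10
Reactants: 18 (2S,4R)-4-dienyl-4-hydroxy-2-methyl-2-[(E)-2-(phenylsulfonyl)ethenyl]butyl acetate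
Product: 19 (2S,4R)-4-(tert-butyldimethylsilyloxy)-4-dienyl-2-methyl-2-[(E)-2-(phenylsulfonyl)ethenyl]butyl acetate
Conditions: TBSCl, imidazole, DMF, rt
Reagents that add atoms: tert-butyldimethylsilyl chloride, CC(C)(C)[Si](C)(C)Cl
Why: silyl ether formation blocks C2–OH against conjugate addition to the vinyl sulfone in the thermal step and enlarges the group that must sit equatorially on the forming ring A.

Step 11
Reactants: 19 (2S,4R)-4-(tert-butyldimethylsilyloxy)-4-dienyl-2-methyl-2-[(E)-2-(phenylsulfonyl)ethenyl]butyl acetate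
Product: 20 19-acetoxy-2α-(tert-butyldimethylsilyloxy)-6α-(phenylsulfonyl)-17-(trimethylsilyl)-14,15-dinorlabd-8-en-13-one ethylene ketal
Conditions: toluene, 2,6-di-tert-butyl-4-methylphenol (cat.), 150 °C, sealed tube
Reagents that add atoms: none
Why: Concerted, asynchronous intramolecular [4+2] cycloaddition of the electron-poor (E)-vinyl sulfone C5=C6 with the electron-rich, fully alkylated diene C7=C8–C9=C10; the closest known reaction type is the intramolecular Diels–Alder reaction of sulfonyl-activated 1,3,9-decatrienes. Ring A closes through the C5–C10 bond across the four-atom tether C1–C4 in a chair-like arrangement, and ring B is the cyclohexene formed by the cycloaddition itself (C6–C7 bond, new C8=C9 alkene). The trans ring fusion (C5–H α, C20 β) should follow from the anti transition state with the sulfone endo, because the C9 side chain clashes with the tether in the syn alternative, and the (E) geometry of C5=C6 places the sulfone on C6 cis to C5–H. The face is chosen by the tether stereocentres: only one chair has the C2 silyloxy group equatorial and avoids a triaxial C2–O/C18/C20 array, so C5 and C10 are set relative to C2 and C4 as in the target. The step needs regioselectivity, which the tether enforces, and the outside position of the tether on C10, which the C9=C10 geometry built in steps 2 to 5 secures; the main risk is the low s-cis population caused by the inside C20 methyl.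

Step 12
Reactants: 20 19-acetoxy-2α-(tert-butyldimethylsilyloxy)-6α-(phenylsulfonyl)-17-(trimethylsilyl)-14,15-dinorlabd-8-en-13-one ethylene ketal
Product: 21 19-acetoxy-2α-(tert-butyldimethylsilyloxy)-17-(trimethylsilyl)-14,15-dinorlabd-8-en-13-one ethylene ketal
Conditions: Na(Hg), Na2HPO4, MeOH–THF, −20 °C
Reagents that add atoms: none
Why: reductive desulfonylation by electron transfer removes the activating group and leaves C6 as CH2, with no leaving group β to the sulfone and the phosphate buffer protecting the acetate.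

Step 13
Reactants: 21 19-acetoxy-2α-(tert-butyldimethylsilyloxy)-17-(trimethylsilyl)-14,15-dinorlabd-8-en-13-one ethylene ketal
Product: 22 19-acetoxy-2α-hydroxy-14,15-dinorlabd-8(17)-en-13-one
Conditions: CF3CO2H–H2O–THF, 0 °C to rt
Reagents that add atoms: water, O
Why: acid-mediated protodesilylation of the allylsilane (SE2' protonation of C9 on the α face, anti to the axial C20, with loss of silicon) should give the exocyclic C8=C17 alkene and C9–H α, while the same medium hydrolyses the dioxolane to the C13 ketone and cleaves the silyl ether at C2.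

Step 14
Reactants: 22 19-acetoxy-2α-hydroxy-14,15-dinorlabd-8(17)-en-13-one
Product: 23 19-acetoxy-2α,7α-dihydroxy-14,15-dinorlabd-8(17)-en-13-one (CNP0139304.2)
Conditions: SeO2 (cat.), t-BuOOH, CH2Cl2, rt
Reagents that add atoms: tert-butyl hydroperoxide, CC(C)(C)OO
Why: selenium dioxide allylic oxidation (Riley oxidation: ene reaction, then [2,3]-sigmatropic shift) of the 1,1-disubstituted alkene should attack the ring CH2 (C7) rather than the tertiary C9–H and deliver oxygen on the less hindered α face, giving the axial 7α-alcohol with the exocyclic alkene restored.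

Compound list
1 | methyl acetoacetate | COC(=O)CC(C)=O | starting material
2 | 2-(2-bromoethyl)-2-methyl-1,3-dioxolane | CC1(CCBr)OCCO1 | starting material
3 | methyl 2-acetyl-4-(2-methyl-1,3-dioxolan-2-yl)butanoate (racemic) | COC(=O)C(CCC1(C)OCCO1)C(C)=O | intermediate
4 | methyl (E)-2-[2-(2-methyl-1,3-dioxolan-2-yl)ethyl]-3-(trifluoromethylsulfonyloxy)but-2-enoate | FC(F)(F)S(=O)(=O)O/C(C)=C(\CCC1(C)OCCO1)C(=O)OC | intermediate
5 | methyl (E)-2-[2-(2-methyl-1,3-dioxolan-2-yl)ethyl]-3-(trimethylstannyl)but-2-enoate | C[Sn](C)(C)/C(C)=C(\CCC1(C)OCCO1)C(=O)OC | intermediate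
6 | (E)-3-[2-(2-methyl-1,3-dioxolan-2-yl)ethyl]-1-(trimethylsilyl)-2-(trimethylsilylmethyl)-4-(trimethylstannyl)pent-3-en-2-ol | C[Sn](C)(C)/C(C)=C(\CCC1(C)OCCO1)C(O)(C[Si](C)(C)C)C[Si](C)(C)C | intermediate
7 | (E)-trimethyl[3-[2-(2-methyl-1,3-dioxolan-2-yl)ethyl]-4-(trimethylsilylmethyl)penta-2,4-dien-2-yl]stannane | C[Sn](C)(C)/C(C)=C(\CCC1(C)OCCO1)C(=C)C[Si](C)(C)C | intermediate
8 | (R)-epichlorohydrin | ClC[C@H]1CO1 | starting material
9 | [(2Z)-3-[2-(2-methyl-1,3-dioxolan-2-yl)ethyl]-4-(trimethylsilylmethyl)penta-2,4-dien-2-yl]lithium (Li trans to C8) | [Li]/C(C)=C(\CCC1(C)OCCO1)C(=C)C[Si](C)(C)C | intermediate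
10 | (R)-2-chloro-1-dienylethanol | ClC[C@H](O)C/C(C)=C(\CCC1(C)OCCO1)C(=C)C[Si](C)(C)C | intermediate
11 | (R)-2-dienyloxirane | C1[C@H](O1)C/C(C)=C(\CCC2(C)OCCO2)C(=C)C[Si](C)(C)C | intermediate
12 | propionic acid | CCC(=O)O | starting material
13 | (4S)-4-dienyl-4-hydroxy-2-methylbutanoic acid (C2 epimers) | OC(=O)C(C)C[C@H](O)C/C(C)=C(\CCC1(C)OCCO1)C(=C)C[Si](C)(C)C | intermediate
14 | (5S)-5-dienyl-3-methyldihydrofuran-2(3H)-one (C3 epimers) | O=C1O[C@H](C/C(C)=C(\CCC2(C)OCCO2)C(=C)C[Si](C)(C)C)CC1C | intermediate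
15 | (E)-1,2-bis(phenylsulfonyl)ethene | O=S(=O)(/C=C/S(=O)(=O)c1ccccc1)c1ccccc1 | starting material
16 | (3S,5R)-5-dienyl-3-methyl-3-[(E)-2-(phenylsulfonyl)ethenyl]dihydrofuran-2(3H)-one | O=C1O[C@H](C/C(C)=C(\CCC2(C)OCCO2)C(=C)C[Si](C)(C)C)C[C@@]1(C)/C=C/S(=O)(=O)c1ccccc1 | intermediate
17 | (2S,4R)-4-dienyl-2-methyl-2-[(E)-2-(phenylsulfonyl)ethenyl]butane-1,4-diol | O=S(=O)(c1ccccc1)/C=C/[C@@](C)(CO)C[C@H](O)C/C(C)=C(\CCC1(C)OCCO1)C(=C)C[Si](C)(C)C | intermediate
18 | (2S,4R)-4-dienyl-4-hydroxy-2-methyl-2-[(E)-2-(phenylsulfonyl)ethenyl]butyl acetate | O=S(=O)(c1ccccc1)/C=C/[C@@](C)(COC(C)=O)C[C@H](O)C/C(C)=C(\CCC1(C)OCCO1)C(=C)C[Si](C)(C)C | intermediate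
19 | (2S,4R)-4-(tert-butyldimethylsilyloxy)-4-dienyl-2-methyl-2-[(E)-2-(phenylsulfonyl)ethenyl]butyl acetate | O=S(=O)(c1ccccc1)/C=C/[C@@](C)(COC(C)=O)C[C@H](O[Si](C)(C)C(C)(C)C)C/C(C)=C(\CCC1(C)OCCO1)C(=C)C[Si](C)(C)C | intermediate
20 | 19-acetoxy-2α-(tert-butyldimethylsilyloxy)-6α-(phenylsulfonyl)-17-(trimethylsilyl)-14,15-dinorlabd-8-en-13-one ethylene ketal | C[Si](C)(C)CC=1C[C@H](S(=O)(=O)c3ccccc3)[C@H]2[C@@](C)(COC(C)=O)C[C@H](O[Si](C)(C)C(C)(C)C)C[C@]2(C)C=1CCC4(C)OCCO4 | intermediate
21 | 19-acetoxy-2α-(tert-butyldimethylsilyloxy)-17-(trimethylsilyl)-14,15-dinorlabd-8-en-13-one ethylene ketal | C[Si](C)(C)CC=1CC[C@H]2[C@@](C)(COC(C)=O)C[C@H](O[Si](C)(C)C(C)(C)C)C[C@]2(C)C=1CCC3(C)OCCO3 | intermediate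
22 | 19-acetoxy-2α-hydroxy-14,15-dinorlabd-8(17)-en-13-one | C=C1CC[C@H]2[C@@](C)(COC(C)=O)C[C@H](O)C[C@]2(C)[C@H]1CCC(C)=O | intermediate
23 | 19-acetoxy-2α,7α-dihydroxy-14,15-dinorlabd-8(17)-en-13-one (CNP0139304.2) | C=C1[C@H](O)C[C@H]2[C@@](C)(COC(C)=O)C[C@H](O)C[C@]2(C)[C@H]1CCC(C)=O | target

Total step count: 14. Longest linear sequence: 14 steps (from 1 to 23).

Steps most likely to fail

Step 11. The cycloaddition may be too slow, because the inside methyl group (C20) disfavours the s-cis diene; 1,5-hydrogen shift within the diene or erosion of the trans selectivity could then take over. Fallback (sets out from 14, comes back at 21): the sulfone is exchanged for a formyl group that permits Lewis-acid catalysis at low temperature. The lithium enolate of 14 is treated with methyl (E)-3-(phenylsulfonyl)acrylate (addition–elimination, again anti to the C2 side chain) to give the acrylate lactone F1. iBu2AlH reduces lactone and ester to the triol F2. MnO2 oxidises only the allylic alcohol to the enal F3. AcCl/2,4,6-collidine gives the C19 acetate F4, and TBSCl/imidazole gives the silyl ether F5. Me2AlCl in CH2Cl2 at −78 °C should then bring about the same intramolecular Diels–Alder reaction to the 6α-formyl adduct F6. Decarbonylation with RhCl(PPh3)3 in toluene at 110 °C returns to 21.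

Step 14. The allylic oxidation may run on to the enone or attack the tertiary allylic C9–H. Fallback (sets out from 21, comes back at 23): oxidation level and configuration at C7 are set in separate operations on protected material. Anhydrous CF3CO2H in CH2Cl2 at −40 °C should effect the protodesilylation alone and give the protected exocyclic alkene F7. SeO2/t-BuOOH followed by Dess–Martin periodinane converges all C7-oxidised material on the enone F8. Corey–Bakshi–Shibata reduction (catecholborane with the enantiomer of 1-methyl-3,3-diphenyltetrahydro-1H,3H-pyrrolo[1,2-c][1,3,2]oxazaborole that delivers hydride to the β face) should give the 7α-alcohol F9 by 1,2-reduction. CF3CO2H–H2O–THF then removes the dioxolane and the silyl ether to give 23.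

Step 9. The acylation may not discriminate well enough between the neopentyl primary and the unhindered secondary hydroxyl group. Fallback (sets out from 17, comes back at 19): both hydroxyl groups are silylated (TBSCl, imidazole, DMF) to the bis-silyl ether F10. The primary silyl ether is cleaved selectively (HF·pyridine, pyridine, THF, 0 °C) to the primary alcohol F11. Acetylation (Ac2O, pyridine, 4-(dimethylamino)pyridine) gives 19.

Further compounds
F1 | step 11 | methyl (E)-3-[(3S,5R)-5-dienyl-3-methyl-2-oxotetrahydrofuran-3-yl]acrylate | O=C1O[C@H](C/C(C)=C(\CCC2(C)OCCO2)C(=C)C[Si](C)(C)C)C[C@@]1(C)/C=C/C(=O)OC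
F2 | step 11 | (2E,4S,6R)-6-dienyl-4-(hydroxymethyl)-4-methylhex-2-ene-1,6-diol | OC/C=C/[C@@](C)(CO)C[C@H](O)C/C(C)=C(\CCC1(C)OCCO1)C(=C)C[Si](C)(C)C
F3 | step 11 | (2E,4S,6R)-6-dienyl-6-hydroxy-4-(hydroxymethyl)-4-methylhex-2-enal | O=C/C=C/[C@@](C)(CO)C[C@H](O)C/C(C)=C(\CCC1(C)OCCO1)C(=C)C[Si](C)(C)C
F4 | step 11 | (2S,4R)-4-dienyl-4-hydroxy-2-methyl-2-[(E)-3-oxoprop-1-enyl]butyl acetate | O=C/C=C/[C@@](C)(COC(C)=O)C[C@H](O)C/C(C)=C(\CCC1(C)OCCO1)C(=C)C[Si](C)(C)C
F5 | step 11 | (2S,4R)-4-(tert-butyldimethylsilyloxy)-4-dienyl-2-methyl-2-[(E)-3-oxoprop-1-enyl]butyl acetate | O=C/C=C/[C@@](C)(COC(C)=O)C[C@H](O[Si](C)(C)C(C)(C)C)C/C(C)=C(\CCC1(C)OCCO1)C(=C)C[Si](C)(C)C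
F6 | step 11 | 19-acetoxy-2α-(tert-butyldimethylsilyloxy)-6α-formyl-17-(trimethylsilyl)-14,15-dinorlabd-8-en-13-one ethylene ketal | C[Si](C)(C)CC=1C[C@H](C=O)[C@H]2[C@@](C)(COC(C)=O)C[C@H](O[Si](C)(C)C(C)(C)C)C[C@]2(C)C=1CCC3(C)OCCO3
F7 | step 14 | 19-acetoxy-2α-(tert-butyldimethylsilyloxy)-14,15-dinorlabd-8(17)-en-13-one ethylene ketal | C=C1CC[C@H]2[C@@](C)(COC(C)=O)C[C@H](O[Si](C)(C)C(C)(C)C)C[C@]2(C)[C@H]1CCC3(C)OCCO3
F8 | step 14 | 19-acetoxy-2α-(tert-butyldimethylsilyloxy)-14,15-dinorlabd-8(17)-ene-7,13-dione 13-ethylene ketal | C=C1C(=O)C[C@H]2[C@@](C)(COC(C)=O)C[C@H](O[Si](C)(C)C(C)(C)C)C[C@]2(C)[C@H]1CCC3(C)OCCO3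
F9 | step 14 | 19-acetoxy-2α-(tert-butyldimethylsilyloxy)-7α-hydroxy-14,15-dinorlabd-8(17)-en-13-one ethylene ketal | C=C1[C@H](O)C[C@H]2[C@@](C)(COC(C)=O)C[C@H](O[Si](C)(C)C(C)(C)C)C[C@]2(C)[C@H]1CCC3(C)OCCO3
F10 | step 9 | (2S,4R)-1,4-bis(tert-butyldimethylsilyloxy)-4-dienyl-2-methyl-2-[(E)-2-(phenylsulfonyl)ethenyl]butane | O=S(=O)(c1ccccc1)/C=C/[C@@](C)(CO[Si](C)(C)C(C)(C)C)C[C@H](O[Si](C)(C)C(C)(C)C)C/C(C)=C(\CCC1(C)OCCO1)C(=C)C[Si](C)(C)C
F11 | step 9 | (2S,4R)-4-(tert-butyldimethylsilyloxy)-4-dienyl-2-methyl-2-[(E)-2-(phenylsulfonyl)ethenyl]butan-1-ol | O=S(=O)(c1ccccc1)/C=C/[C@@](C)(CO)C[C@H](O[Si](C)(C)C(C)(C)C)C/C(C)=C(\CCC1(C)OCCO1)C(=C)C[Si](C)(C)C
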